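The ring is one ester (C1 and the ring O) closing an unbroken run of 31 methylenes (C2–C32), so the real task is an end-differentiated C32 chain whose mid-chain bond C17–C18 has no functional group within fifteen carbons. The route forms exactly this C(sp3)–C(sp3) bond by mixed Kolbe electrolysis. Anodic decarboxylation of 16-bromohexadecanoic acid and mono-tert-butyl octadecanedioate gives a C15 and a C17 primary radical, and their coupling should deliver the whole seco chain in one operation, with no unsaturation or auxiliary to erase. Both precursors are commercial fatty acids. Ester acidolysis and a caesium carboxylate closure onto the C32 bromide finish the strain-free 33-membered lactone.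

Key step: step 1

Remark: the SMILES is read as a 33-membered oxacycle with C1(=O), 31 CH2 (C2–C32, acid numbering) and the ring O on C32 (C32H62O2); it has no stereocentre, so there is no enantiomer to control.

Step 1
Reactants: 1 16-bromohexadecanoic acid; 2 18-(tert-butoxy)-18-oxooctadecanoic acid (mono-tert-butyl octadecanedioate)
Product: 5 tert-butyl 32-bromodotriacontanoate, via 15-bromopentadecyl radical 3 (not isolated), via 17-tert-butoxy-17-oxoheptadecyl radical 4 (not isolated)
Conditions: 1 (1 equiv), 2 (3 equiv), KOH (5 mol % of total acid), MeOH with a stirred heptane layer, Pt anode/Pt cathode, undivided cell, constant current ca. 0.25 A cm⁻², 45–50 °C, until the electrolyte turns faintly alkaline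
Reagents that add atoms: none
Why: Mixed Kolbe electrolysis: at the platinum anode under high current density the carboxylates of 1 and 2 are each oxidised by one electron to acyloxy radicals that lose CO2 at once, and the primary alkyl radicals 3 and 4, formed side by side at high concentration in the anode layer, combine to the C17–C18 bond. The closest known reaction type is the cross-Kolbe coupling of a dicarboxylic acid half-ester with an ω-substituted fatty acid, the classical entry to long-chain difunctional acids. No ring is closed and no stereocentre is formed; the step sets the full C32 skeleton with both termini already differentiated (C32–Br and the C1 ester). The selectivities needed are cross- over homo-coupling and radical coupling over further oxidation to the cation: the first is only statistical and is steered by the threefold excess of the cheaper acid 2, and the three coupling products carry zero, one and two ester groups, so they should separate by polarity; the second is secured by the unbranched primary radicals (no α-substituent to stabilise a cation), the platinum anode, the weakly acidic, partly neutralised methanol and the high current density. The bromide and the tert-butyl ester sit 15 and 16 carbons from the radical centres and should not be touched at the anode, and at the platinum cathode proton reduction runs far positive of C–Br reduction; the heptane layer should keep the waxy products off the electrode.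

Step 2
Reactants: 5 tert-butyl 32-bromodotriacontanoate
Product: 6 32-bromodotriacontanoic acid
Conditions: TFA, CH2Cl2 (1:2), rt to 35 °C
Reagents that add atoms: none
Why: Acidolysis of a tert-butyl ester (alkyl–oxygen cleavage with loss of the tert-butyl cation as isobutene) needs no nucleophile, so the primary C32 bromide should survive untouched.

Step 3
Reactants: 6 32-bromodotriacontanoic acid
Product: 8 oxacyclotritriacontan-2-one (the target), via caesium 32-bromodotriacontanoate 7 (not isolated)
Conditions: Cs2CO3 (3 equiv), DMF, 80 °C, slow addition of 6 (warm THF/DMF) over 24 h, final concentration ≤ 2 mM
Reagents that add atoms: none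
Why: Caesium carboxylate macrolactonisation (intramolecular SN2 O-alkylation): the weakly ion-paired carboxylate displaces the primary bromide in a strain-free 33-membered closure, and slow addition should hold the stationary concentration below the effective molarity of a large ring so that cyclisation outruns oligo-esterification.

Compound list
1 | 16-bromohexadecanoic acid | OC(=O)CCCCCCCCCCCCCCCBr | starting material
2 | 18-(tert-butoxy)-18-oxooctadecanoic acid (mono-tert-butyl octadecanedioate) | OC(=O)CCCCCCCCCCCCCCCCC(=O)OC(C)(C)C | starting material
3 | 15-bromopentadecyl radical | [CH2]CCCCCCCCCCCCCCBr | intermediate
4 | 17-tert-butoxy-17-oxoheptadecyl radical | [CH2]CCCCCCCCCCCCCCCC(=O)OC(C)(C)C | intermediate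
5 | tert-butyl 32-bromodotriacontanoate | CC(C)(C)OC(=O)CCCCCCCCCCCCCCCCCCCCCCCCCCCCCCCBr | intermediate
6 | 32-bromodotriacontanoic acid | OC(=O)CCCCCCCCCCCCCCCCCCCCCCCCCCCCCCCBr | intermediate
7 | caesium 32-bromodotriacontanoate | [Cs+].[O-]C(=O)CCCCCCCCCCCCCCCCCCCCCCCCCCCCCCCBr | intermediate
8 | oxacyclotritriacontan-2-one (32-dotriacontanolide) | O=C1CCCCCCCCCCCCCCCCCCCCCCCCCCCCCCCO1 | target

Total step count: 3
Longest linear sequence: 3 steps

Steps most likely to fail

1. Step 1 (key step). Homo-coupling may consume the limiting acid beyond its statistical share, and the waxy C30–C36 products may foul the anode, so that the potential drifts and the radicals are over-oxidised to cations (Hofer–Moest pathway, giving methyl ethers and alkenes). The fallback replaces radical dimerisation by a two-electron organometallic coupling; it sets out from 1 and returns to the route at 6. Commercial 16-bromohexadecan-1-ol is protected with 3,4-dihydro-2H-pyran (PPTS, CH2Cl2) as 2-[(16-bromohexadecyl)oxy]oxane F1 and converted with Mg in THF into {16-[(oxan-2-yl)oxy]hexadecyl}magnesium bromide F2. Of this reagent, 2.2 equivalents (the first deprotonates the acid) are coupled with 1 under Li2CuCl4 catalysis (THF, −20 to 0 °C); this copper-catalysed Grignard–alkyl bromide coupling should displace the C16 bromide of the magnesium carboxylate and give, after acidic work-up, 32-[(oxan-2-yl)oxy]dotriacontanoic acid F3, the new bond now being C16–C17. Heating F3 in 48% aqueous HBr/acetic acid should cleave the acetal and convert the liberated primary alcohol into the bromide, which is 6; step 3 then follows.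

2. Step 3. Intermolecular O-alkylation (linear oligoesters, the 66-membered diolide) may outrun ring closure if the caesium soap aggregates or precipitates, and carbonate may slowly attack the bromide. The fallback activates the acyl group instead of alkylating the carboxylate; it sets out from 6 and returns at 8. Compound 6 is heated with excess aqueous KOH in dioxane (reflux, then acidification; any ester formed on the way is saponified again) to give 32-hydroxydotriacontanoic acid F4. Yamaguchi macrolactonisation follows: 2,4,6-trichlorobenzoyl chloride and Et3N in THF give the mixed anhydride 32-hydroxydotriacontanoic 2,4,6-trichlorobenzoic anhydride F5, which is added slowly to DMAP in toluene at reflux and should close the same ring at the C1–O acyl bond to give 8.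

3. Step 2. Acidolysis may stay incomplete because the waxy C36 ester separates from the TFA medium, and material may be lost when the poorly soluble bromo acid is freed from tert-butyl-derived by-products. The fallback uses a different protecting group, cleaved by acyl–oxygen hydrolysis; it sets out from 1 and returns at 6. The electrolysis of step 1 is run with commercial 18-methoxy-18-oxooctadecanoic acid (monomethyl octadecanedioate) in place of 2 to give methyl 32-bromodotriacontanoate F6. This ester is hydrolysed in 48% aqueous HBr/acetic acid at 100 °C, where the mixture is homogeneous and bromide is the only nucleophile, so the C32–Br bond should be preserved, to give 6.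

Further compounds
F1 | step 1 | 2-[(16-bromohexadecyl)oxy]oxane | BrCCCCCCCCCCCCCCCCOC1CCCCO1
F2 | step 1 | {16-[(oxan-2-yl)oxy]hexadecyl}magnesium bromide | Br[Mg]CCCCCCCCCCCCCCCCOC1CCCCO1
F3 | step 1 | 32-[(oxan-2-yl)oxy]dotriacontanoic acid | OC(=O)CCCCCCCCCCCCCCCCCCCCCCCCCCCCCCCOC1CCCCO1
F4 | step 3 | 32-hydroxydotriacontanoic acid | OC(=O)CCCCCCCCCCCCCCCCCCCCCCCCCCCCCCCO
F5 | step 3 | 32-hydroxydotriacontanoic 2,4,6-trichlorobenzoic anhydride | O=C(OC(=O)CCCCCCCCCCCCCCCCCCCCCCCCCCCCCCCO)c1c(Cl)cc(Cl)cc1Cl
F6 | step 2 | methyl 32-bromodotriacontanoate | COC(=O)CCCCCCCCCCCCCCCCCCCCCCCCCCCCCCCBr
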